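The route rests on disconnecting the C2–C3 bond of the 2,3-dihydro-1,4-benzodioxine ring, the bond that joins the two stereocentres, each of which carries one ring oxygen (O1 at C2, O4 at C3). The precursor is an achiral flavone catechol bis-ether: a formylmethyl group on O1 (flavone 4′-O) and a 4-benzyloxy-3-methoxybenzyl group on O4 (3′-O). In one operation, DDQ turns the electron-rich benzylic ether into an oxocarbenium ion and a chiral secondary amine turns the aldehyde into an enamine; their union closes the dioxane ring by C–C bond formation and sets both stereocentres (trans, 2R,3R). Regiochemistry is fixed beforehand by two ordinary O-alkylations.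

Key step: step 7

Assumption: compounds 1, 3 and 6 are taken as commercially available; the locants O1, C2, C3, O4 are those of the benzodioxine ring of the target (O1 = flavone 4′-O, O4 = flavone 3′-O).

Step 1
Reactants: 1 3,4-dihydroxy-5-methoxybenzaldehyde
Product: 2 3-hydroxy-4-(2-hydroxyethoxy)-5-methoxybenzaldehyde
Conditions: 2-bromoethanol (1.2 equiv), K2CO3 (1.0 equiv), KI (cat.), DMF, 60 °C
Reagents that add atoms: 2-bromoethanol, OCCBr
Why: Williamson etherification in which the 4-OH, para to the formyl group, is the more acidic phenol, so that with one equivalent of carbonate only its phenoxide should form and be alkylated.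

Step 2
Reactants: 2 3-hydroxy-4-(2-hydroxyethoxy)-5-methoxybenzaldehyde; 3 1-[2,4-bis(benzyloxy)-6-hydroxyphenyl]ethanone
Product: 4 (E)-1-[2,4-bis(benzyloxy)-6-hydroxyphenyl]-3-[3-hydroxy-4-(2-hydroxyethoxy)-5-methoxyphenyl]prop-2-en-1-one
Conditions: KOH (50% aq.), EtOH, rt, 48 h; then dilute HCl
Reagents that add atoms: none
Why: Claisen–Schmidt condensation of the acetophenone enolate with the non-enolisable aldehyde, followed by dehydration to the E-enone; the meta-phenoxide deactivates the aldehyde only mildly.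

Step 3
Reactants: 4 (E)-1-[2,4-bis(benzyloxy)-6-hydroxyphenyl]-3-[3-hydroxy-4-(2-hydroxyethoxy)-5-methoxyphenyl]prop-2-en-1-one
Product: 5 5,7-bis(benzyloxy)-2-[3-hydroxy-4-(2-hydroxyethoxy)-5-methoxyphenyl]-4H-chromen-4-one
Conditions: I2 (10 mol%), DMSO, 120 °C; Na2S2O3 work-up
Reagents that add atoms: none
Why: Iodine-catalysed oxidative cyclisation of a 2′-hydroxychalcone to the flavone (oxa-Michael addition, α-iodination, loss of HI, with DMSO reoxidising iodide), conditions that benzyl aryl ethers should tolerate.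

Step 4
Reactants: 6 [4-(benzyloxy)-3-methoxyphenyl]methanol
Product: 7 1-(benzyloxy)-4-(chloromethyl)-2-methoxybenzene
Conditions: SOCl2 (1.2 equiv), CH2Cl2, 0 °C to rt; used crude
Reagents that add atoms: thionyl chloride, O=S(Cl)Cl
Why: Chlorodehydroxylation of an electron-rich benzylic alcohol through its chlorosulfite, a standard conversion for alkoxybenzyl alcohols.

Step 5
Reactants: 5 5,7-bis(benzyloxy)-2-[3-hydroxy-4-(2-hydroxyethoxy)-5-methoxyphenyl]-4H-chromen-4-one; 7 1-(benzyloxy)-4-(chloromethyl)-2-methoxybenzene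
Product: 8 5,7-bis(benzyloxy)-2-[3-{[4-(benzyloxy)-3-methoxybenzyl]oxy}-4-(2-hydroxyethoxy)-5-methoxyphenyl]-4H-chromen-4-one
Conditions: K2CO3, Bu4NI (cat.), DMF, 50 °C
Reagents that add atoms: none
Why: Williamson etherification that should be chemoselective, because carbonate deprotonates the 3′-phenol but not the primary alcohol.

Step 6
Reactants: 8 5,7-bis(benzyloxy)-2-[3-{[4-(benzyloxy)-3-methoxybenzyl]oxy}-4-(2-hydroxyethoxy)-5-methoxyphenyl]-4H-chromen-4-one
Product: 9 {2-[(4-(benzyloxy)-3-methoxybenzyl)oxy]-4-[5,7-bis(benzyloxy)-4-oxo-4H-chromen-2-yl]-6-methoxyphenoxy}acetaldehyde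
Conditions: Dess–Martin periodinane (1.3 equiv), pyridine, CH2Cl2, 0 °C to rt; used at once
Reagents that add atoms: none
Why: Dess–Martin oxidation of the primary alcohol to the aldehyde under buffered, non-aqueous conditions that should leave the aryl ethers, the acid-sensitive dialkoxybenzyl ether and the chromone untouched.

Step 7
Reactants: 9 {2-[(4-(benzyloxy)-3-methoxybenzyl)oxy]-4-[5,7-bis(benzyloxy)-4-oxo-4H-chromen-2-yl]-6-methoxyphenoxy}acetaldehyde
Product: 12 5,7-bis(benzyloxy)-2-[(2R,3R)-3-(4-(benzyloxy)-3-methoxyphenyl)-2-(hydroxymethyl)-8-methoxy-2,3-dihydro-1,4-benzodioxin-6-yl]-4H-chromen-4-one, via O-aryl oxocarbenium ion 10 (not isolated), via trans-benzodioxine-2-carbaldehyde 11 (not isolated)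
Conditions: DDQ (1.05 equiv), 4 Å MS, CH2Cl2 (0.02 M), 0 °C; then (R)-α,α-diphenylprolinol trimethylsilyl ether (20 mol%), −30 °C; then NaBH4, MeOH, −30 to 0 °C
Reagents that add atoms: none
Why: Proposed new method: DDQ should abstract hydride from the 3,4-dialkoxybenzylic C–H of the O4-benzyl ether to give oxocarbenium ion 10, while the amine converts the tethered aryloxyacetaldehyde into an (E)-enamine whose α-carbon attacks the cationic carbon; the closest known reaction types are the amine-catalysed enantioselective oxidative coupling of benzylic ethers with aldehydes and DDQ-mediated oxidative cyclisations onto oxocarbenium ions, extended here to an intramolecular case on an aryl benzyl ether. The dioxane ring closes by C2–C3 bond formation, 6-endo-trig at the O4=C3 oxocarbenium and enolexo with respect to the enamine, through a chair-like transition state. C2 is set by the catalyst, whose diphenyl(silyloxy)methyl group shields one enamine face, so that by the usual steric model the (R)-catalyst is expected to give the 2S aldehyde 11 (2R after reduction, because the CIP ranking changes); C3 is set relative to C2 by the chair on an (E)-oxocarbenium with the aryl group pseudo-equatorial, which gives trans. Site selectivity of the oxidation is secured by the dialkoxybenzyl group, since plain benzyl ethers and the flavone are inert to DDQ at 0 °C, and trans selectivity is reinforced thermodynamically because C2 of 11 can epimerise. Aldehyde 11 is reduced in the same flask to stop β-aryloxy elimination and epimerisation, the flavone carbonyl being too unreactive toward NaBH4 at this temperature to compete.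

Step 8
Reactants: 12 5,7-bis(benzyloxy)-2-[(2R,3R)-3-(4-(benzyloxy)-3-methoxyphenyl)-2-(hydroxymethyl)-8-methoxy-2,3-dihydro-1,4-benzodioxin-6-yl]-4H-chromen-4-one
Product: 13 5′-methoxyhydnocarpin
Conditions: H2 (1 atm), 10% Pd/C, THF–MeOH, rt
Reagents that add atoms: none
Why: Catalytic hydrogenolysis of the three benzyl aryl ethers, which should be faster than cleavage of the cyclic benzylic C3–O4 bond or saturation of the chromone C2=C3 bond under these mild conditions; no stereocentre is touched.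

Compound list
1 | 3,4-dihydroxy-5-methoxybenzaldehyde | COc1cc(C=O)cc(O)c1O | starting material
2 | 3-hydroxy-4-(2-hydroxyethoxy)-5-methoxybenzaldehyde | COc1cc(C=O)cc(O)c1OCCO | intermediate
3 | 1-[2,4-bis(benzyloxy)-6-hydroxyphenyl]ethanone | CC(=O)c1c(O)cc(OCc2ccccc2)cc1OCc1ccccc1 | starting material
4 | (E)-1-[2,4-bis(benzyloxy)-6-hydroxyphenyl]-3-[3-hydroxy-4-(2-hydroxyethoxy)-5-methoxyphenyl]prop-2-en-1-one | O=C(/C=C/c1cc(O)c(OCCO)c(OC)c1)c1c(O)cc(OCc2ccccc2)cc1OCc1ccccc1 | intermediate
5 | 5,7-bis(benzyloxy)-2-[3-hydroxy-4-(2-hydroxyethoxy)-5-methoxyphenyl]-4H-chromen-4-one | COc1cc(-c2cc(=O)c3c(OCc4ccccc4)cc(OCc4ccccc4)cc3o2)cc(O)c1OCCO | intermediate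
6 | [4-(benzyloxy)-3-methoxyphenyl]methanol | COc1cc(CO)ccc1OCc1ccccc1 | starting material
7 | 1-(benzyloxy)-4-(chloromethyl)-2-methoxybenzene | COc1cc(CCl)ccc1OCc1ccccc1 | intermediate
8 | 5,7-bis(benzyloxy)-2-[3-{[4-(benzyloxy)-3-methoxybenzyl]oxy}-4-(2-hydroxyethoxy)-5-methoxyphenyl]-4H-chromen-4-one | COc1cc(COc2cc(-c3cc(=O)c4c(OCc5ccccc5)cc(OCc5ccccc5)cc4o3)cc(OC)c2OCCO)ccc1OCc1ccccc1 | intermediate
9 | {2-[(4-(benzyloxy)-3-methoxybenzyl)oxy]-4-[5,7-bis(benzyloxy)-4-oxo-4H-chromen-2-yl]-6-methoxyphenoxy}acetaldehyde | COc1cc(COc2cc(-c3cc(=O)c4c(OCc5ccccc5)cc(OCc5ccccc5)cc4o3)cc(OC)c2OCC=O)ccc1OCc1ccccc1 | intermediate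
10 | O-aryl oxocarbenium ion from 9, ion pair with the DDQ-derived hydroquinone monoanion (not isolated) | COc1cc(C=[O+]c2cc(-c3cc(=O)c4c(OCc5ccccc5)cc(OCc5ccccc5)cc4o3)cc(OC)c2OCC=O)ccc1OCc1ccccc1.[O-]c1c(Cl)c(Cl)c(O)c(C#N)c1C#N | intermediate
11 | (2S,3R)-3-[4-(benzyloxy)-3-methoxyphenyl]-6-[5,7-bis(benzyloxy)-4-oxo-4H-chromen-2-yl]-8-methoxy-2,3-dihydro-1,4-benzodioxine-2-carbaldehyde, trans (not isolated) | COc1cc([C@H]2Oc3cc(-c4cc(=O)c5c(OCc6ccccc6)cc(OCc6ccccc6)cc5o4)cc(OC)c3O[C@@H]2C=O)ccc1OCc1ccccc1 | intermediate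
12 | 5,7-bis(benzyloxy)-2-[(2R,3R)-3-(4-(benzyloxy)-3-methoxyphenyl)-2-(hydroxymethyl)-8-methoxy-2,3-dihydro-1,4-benzodioxin-6-yl]-4H-chromen-4-one | COc1cc([C@H]2Oc3cc(-c4cc(=O)c5c(OCc6ccccc6)cc(OCc6ccccc6)cc5o4)cc(OC)c3O[C@@H]2CO)ccc1OCc1ccccc1 | intermediate
13 | 5′-methoxyhydnocarpin, 5,7-dihydroxy-2-[(2R,3R)-3-(4-hydroxy-3-methoxyphenyl)-2-(hydroxymethyl)-8-methoxy-2,3-dihydro-1,4-benzodioxin-6-yl]-4H-chromen-4-one | COc1cc([C@H]2Oc3cc(-c4cc(=O)c5c(O)cc(O)cc5o4)cc(OC)c3O[C@@H]2CO)ccc1O | target

Total step count: 8. Longest linear sequence: 7 (steps 1, 2, 3, 5, 6, 7, 8; step 4 is a one-step side branch).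

Steps most likely to fail

Step 7. The oxocarbenium ion may be lost to traces of water (oxidative debenzylation at O4) or be captured unproductively by the amine. The enamine may close the ring with poor facial selectivity. The β-aryloxy aldehyde may open by elimination before it is reduced. The fallback uses known chemistry and a C–O bond-forming annulation with resolution; it sets out from 1 and 3 and comes back to the route at 13. Both phenols of 1 are protected with MOMCl and iPr2NEt to give 3,4-bis(methoxymethoxy)-5-methoxybenzaldehyde F1. Claisen–Schmidt condensation with 3 gives (E)-1-[2,4-bis(benzyloxy)-6-hydroxyphenyl]-3-[3,4-bis(methoxymethoxy)-5-methoxyphenyl]prop-2-en-1-one F2. Iodine in DMSO gives 5,7-bis(benzyloxy)-2-[3,4-bis(methoxymethoxy)-5-methoxyphenyl]-4H-chromen-4-one F3, and HCl in MeOH–THF frees the catechol 5,7-bis(benzyloxy)-2-(3,4-dihydroxy-5-methoxyphenyl)-4H-chromen-4-one F4; any MOM loss in the iodine step is harmless. Silver carbonate-mediated oxidative coupling of F4 with coniferyl alcohol (phenoxyl radical coupling, then closure of the quinone methide) should give racemic trans-5,7-di-O-benzyl-5′-methoxyhydnocarpin F5. Chromatography on a chiral stationary phase then gives (2R,3R)-5,7-di-O-benzyl-5′-methoxyhydnocarpin F6, which is debenzylated under the conditions of step 8 to 13.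

Step 3. Hot iodine in DMSO may iodinate the ring next to the free 3′-phenol or oxidise the primary alcohol. The fallback sets out from 4 and comes back at 5. Oxa-Michael isomerisation of 4 (NaOAc, EtOH, reflux) gives racemic 5,7-bis(benzyloxy)-2-[3-hydroxy-4-(2-hydroxyethoxy)-5-methoxyphenyl]chroman-4-one F7, and iodine-free dehydrogenation with DDQ in dioxane at reflux gives 5.

Step 8. Over-reduction may occur: hydrogenolysis of the benzylic C3–O4 bond of the dioxane ring, or saturation of the chromone C2=C3 bond. The fallback sets out from 12 and comes back at 13: non-reductive debenzylation with BCl3 and pentamethylbenzene as benzyl-cation scavenger in CH2Cl2 at −78 °C. No new compound arises on this path, which is entered below as F0.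

Further compounds
F1 | step 7 | 3,4-bis(methoxymethoxy)-5-methoxybenzaldehyde | COCOc1cc(C=O)cc(OC)c1OCOC
F2 | step 7 | (E)-1-[2,4-bis(benzyloxy)-6-hydroxyphenyl]-3-[3,4-bis(methoxymethoxy)-5-methoxyphenyl]prop-2-en-1-one | COCOc1cc(/C=C/C(=O)c2c(O)cc(OCc3ccccc3)cc2OCc2ccccc2)cc(OC)c1OCOC
F3 | step 7 | 5,7-bis(benzyloxy)-2-[3,4-bis(methoxymethoxy)-5-methoxyphenyl]-4H-chromen-4-one | COCOc1cc(-c2cc(=O)c3c(OCc4ccccc4)cc(OCc4ccccc4)cc3o2)cc(OC)c1OCOC
F4 | step 7 | 5,7-bis(benzyloxy)-2-(3,4-dihydroxy-5-methoxyphenyl)-4H-chromen-4-one | COc1cc(-c2cc(=O)c3c(OCc4ccccc4)cc(OCc4ccccc4)cc3o2)cc(O)c1O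
F5 | step 7 | racemic trans-5,7-di-O-benzyl-5′-methoxyhydnocarpin | COc1cc([C@H]2Oc3cc(-c4cc(=O)c5c(OCc6ccccc6)cc(OCc6ccccc6)cc5o4)cc(OC)c3O[C@@H]2CO)ccc1O.COc1cc([C@@H]2Oc3cc(-c4cc(=O)c5c(OCc6ccccc6)cc(OCc6ccccc6)cc5o4)cc(OC)c3O[C@H]2CO)ccc1O
F6 | step 7 | (2R,3R)-5,7-di-O-benzyl-5′-methoxyhydnocarpin | COc1cc([C@H]2Oc3cc(-c4cc(=O)c5c(OCc6ccccc6)cc(OCc6ccccc6)cc5o4)cc(OC)c3O[C@@H]2CO)ccc1O
F7 | step 3 | racemic 5,7-bis(benzyloxy)-2-[3-hydroxy-4-(2-hydroxyethoxy)-5-methoxyphenyl]chroman-4-one | COc1cc(C2CC(=O)c3c(OCc4ccccc4)cc(OCc4ccccc4)cc3O2)cc(O)c1OCCO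
F0 | step 8 | none | none
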